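**Assumption:** positions follow geldanamycin numbering (C1 amide carbonyl … C15 benzylic carbinol, arene C16–C21, N on C20); Cp ligands are drawn σ-bonded in SMILES; a named chiral ligand or reagent means the enantiomer that gives the face selectivity stated.

## Retrosynthetic overview

1. The 19-membered lactam is the only ring made (the arene is bought). It is closed last but one by intramolecular CuI/diamine N-arylation of the C1 primary enamide with the aryl bromide (N–C20), followed by global desilylation.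
2. The seco chain is cut at C7–C8: hydrozirconation/Zr-to-Zn transmetalation of a C8–C21 methyl alkyne (East fragment), then chelation-controlled addition to a C1–C7 α-methoxy aldehyde (West fragment).
3. East fragment: C14/C15 by Brown (Z)-crotylboration of the aryl aldehyde, C12 by catalytic asymmetric alkenylzinc addition, C10/C11 by allenylstannane SE2' propargylation of the C11 α-methoxy aldehyde.
4. West fragment: C6 from (S)-5-(hydroxymethyl)butyrolactone; C2=C3 by lactol Wittig olefination.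
5. The allenylstannane (C8–C10) comes from pent-3-yn-2-one by transfer hydrogenation, mesylation and anti SN2' stannylation.

## East fragment, part 1 (C11–C21)

Step 1
Reactants: 1 3-bromo-5-hydroxybenzaldehyde
Product: 2 3-bromo-5-(triisopropylsilyloxy)benzaldehyde
Conditions: TIPSCl, imidazole, DMF, rt
Reagents that add atoms: triisopropylsilyl chloride (CC(C)[Si](Cl)(C(C)C)C(C)C)
Why: Phenol O-silylation gives an aryl TIPS ether that survives the later Lewis acids and mild bases and leaves with fluoride at the end.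

Step 2
Reactants: 2 3-bromo-5-(triisopropylsilyloxy)benzaldehyde
Product: 4 (1R,2S)-1-[3-bromo-5-(triisopropylsilyloxy)phenyl]-2-methylbut-3-en-1-ol, via borinate ester 3 (not isolated)
Conditions: cis-2-butene, n-BuLi, KOtBu, THF, −78 to −45 °C; Ipc2BOMe derived from (−)-α-pinene, −78 °C; BF3·OEt2; then 2, −78 °C; NaBO3·4H2O, H2O, rt
Reagents that add atoms: cis-2-butene (C/C=C\C)
Why: Brown asymmetric (Z)-crotylboration through a chair transition state gives the 14,15-syn pair, and the Ipc2B group from (−)-α-pinene directs Re-face attack, setting C14 (S) and C15 (R).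

Step 3
Reactants: 4 (1R,2S)-1-[3-bromo-5-(triisopropylsilyloxy)phenyl]-2-methylbut-3-en-1-ol
Product: 5 (1R,2S)-1-[3-bromo-5-(triisopropylsilyloxy)phenyl]-1-(tert-butyldimethylsilyloxy)-2-methylbut-3-ene
Conditions: TBSOTf, 2,6-lutidine, CH2Cl2, −78 to 0 °C
Reagents that add atoms: tert-butyldimethylsilyl triflate (CC(C)(C)[Si](C)(C)OS(=O)(=O)C(F)(F)F)
Why: Silylation of the benzylic alcohol with a silyl triflate gives a robust TBS ether without touching the stereocentres.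

Step 4
Reactants: 5 (1R,2S)-1-[3-bromo-5-(triisopropylsilyloxy)phenyl]-1-(tert-butyldimethylsilyloxy)-2-methylbut-3-ene
Product: 7 (3S,4R)-4-[3-bromo-5-(triisopropylsilyloxy)phenyl]-4-(tert-butyldimethylsilyloxy)-3-methylbutan-1-ol, via B-alkyl-9-BBN adduct 6 (not isolated)
Conditions: 9-BBN, THF, 0 °C to rt; NaBO3·4H2O, H2O, rt
Reagents that add atoms: sodium perborate ([Na+].[O-]OB=O)
Why: Anti-Markovnikov hydroboration–oxidation of the terminal alkene with the bulky 9-BBN puts the oxygen on C12; the aryl bromide and silyl ethers are inert.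

Step 5
Reactants: 7 (3S,4R)-4-[3-bromo-5-(triisopropylsilyloxy)phenyl]-4-(tert-butyldimethylsilyloxy)-3-methylbutan-1-ol
Product: 8 (3S,4R)-4-[3-bromo-5-(triisopropylsilyloxy)phenyl]-4-(tert-butyldimethylsilyloxy)-3-methylbutanal
Conditions: Dess–Martin periodinane, NaHCO3, CH2Cl2, rt
Reagents that add atoms: none
Why: Buffered Dess–Martin oxidation gives the aldehyde, whose β-stereocentre cannot epimerise.

Step 6
Reactants: 8 (3S,4R)-4-[3-bromo-5-(triisopropylsilyloxy)phenyl]-4-(tert-butyldimethylsilyloxy)-3-methylbutanal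
Product: 9 (1R,2S,4S,5E)-1-[3-bromo-5-(triisopropylsilyloxy)phenyl]-1-(tert-butyldimethylsilyloxy)-2-methyldec-5-en-4-ol
Conditions: 1-hexyne, Cy2BH, toluene, 0 °C to rt; ZnMe2, −78 °C; (+)-MIB (5 mol %); then 8, −20 to 0 °C; aq NH4Cl
Reagents that add atoms: 1-hexyne (C#CCCCC)
Why: Oppolzer–Walsh catalytic asymmetric alkenylzinc addition (hydroboration, B-to-Zn transmetalation, amino-alcohol catalysis) delivers the alkenyl group to the Re face by ligand control, setting C12 (S).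

Step 7
Reactants: 9 (1R,2S,4S,5E)-1-[3-bromo-5-(triisopropylsilyloxy)phenyl]-1-(tert-butyldimethylsilyloxy)-2-methyldec-5-en-4-ol
Product: 10 (1R,2S,4S,5E)-1-[3-bromo-5-(triisopropylsilyloxy)phenyl]-1-(tert-butyldimethylsilyloxy)-4-methoxy-2-methyldec-5-ene
Conditions: Me3OBF4, 1,8-bis(dimethylamino)naphthalene, CH2Cl2, 0 °C to rt
Reagents that add atoms: trimethyloxonium tetrafluoroborate (C[O+](C)C.F[B-](F)(F)F)
Why: Non-basic O-methylation with an oxonium salt installs the C12 methyl ether without alkoxide-induced silyl migration.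

Step 8
Reactants: 10 (1R,2S,4S,5E)-1-[3-bromo-5-(triisopropylsilyloxy)phenyl]-1-(tert-butyldimethylsilyloxy)-4-methoxy-2-methyldec-5-ene
Product: 12 (2S,4S,5R)-5-[3-bromo-5-(triisopropylsilyloxy)phenyl]-5-(tert-butyldimethylsilyloxy)-2-methoxy-4-methylpentanal, via ozonide 11 (not isolated)
Conditions: O3, CH2Cl2, −78 °C; PPh3, −78 °C to rt
Reagents that add atoms: ozone (O=[O+][O-])
Why: Ozonolysis with reductive work-up cleaves the disubstituted alkene (much faster than the bromoarene reacts) and unveils the C11 α-methoxy aldehyde with C12 intact.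

## Allenylstannane branch (C8–C10)

Step 9
Reactants: 13 pent-3-yn-2-one
Product: 14 (S)-pent-3-yn-2-ol
Conditions: RuCl[(S,S)-TsDPEN](p-cymene) (0.5 mol %), KOH (1 mol %), i-PrOH, rt
Reagents that add atoms: none
Why: Noyori asymmetric transfer hydrogenation of the ynone, in which the alkynyl group plays the role of the aryl group of acetophenone, gives the (S)-propargylic alcohol.

Step 10
Reactants: 14 (S)-pent-3-yn-2-ol
Product: 15 (S)-pent-3-yn-2-yl methanesulfonate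
Conditions: MsCl, Et3N, CH2Cl2, −78 to 0 °C
Reagents that add atoms: methanesulfonyl chloride (CS(=O)(=O)Cl)
Why: O-sulfonylation activates the propargylic position with retention at the stereocentre.

Step 11
Reactants: 15 (S)-pent-3-yn-2-yl methanesulfonate
Product: 16 (M)-tributyl(penta-2,3-dien-2-yl)stannane
Conditions: Bu3SnH, LiN(i-Pr)2, THF, 0 °C; CuBr·SMe2, −78 °C; then 15, −78 °C
Reagents that add atoms: tributyltin hydride (CCCC[SnH](CCCC)CCCC)
Why: Anti SN2' displacement of the propargylic mesylate by the stannylcopper reagent transfers central to axial chirality and gives the (M)-allene.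

## East fragment, part 2 (C8–C21)

Step 12
Reactants: 12 (2S,4S,5R)-5-[3-bromo-5-(triisopropylsilyloxy)phenyl]-5-(tert-butyldimethylsilyloxy)-2-methoxy-4-methylpentanal and 16 (M)-tributyl(penta-2,3-dien-2-yl)stannane
Product: 17 (1R,2S,4S,5R,6S)-1-[3-bromo-5-(triisopropylsilyloxy)phenyl]-1-(tert-butyldimethylsilyloxy)-4-methoxy-2,6-dimethylnon-7-yn-5-ol
Conditions: BF3·OEt2, CH2Cl2, −78 °C; aq NaHCO3
Reagents that add atoms: none
Why: Marshall propargylation: anti SE2' attack of the allene through an open transition state gives the 10,11-syn adduct with C10 (S), and Felkin (non-chelate) addition to the α-methoxy aldehyde gives 11,12-anti, a matched pairing that sets C11 (R).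

Step 13
Reactants: 17 (1R,2S,4S,5R,6S)-1-[3-bromo-5-(triisopropylsilyloxy)phenyl]-1-(tert-butyldimethylsilyloxy)-4-methoxy-2,6-dimethylnon-7-yn-5-ol
Product: 18 (1R,2S,4S,5R,6S)-1-[3-bromo-5-(triisopropylsilyloxy)phenyl]-1-(tert-butyldimethylsilyloxy)-4-methoxy-2,6-dimethyl-5-(triethylsilyloxy)non-7-yne
Conditions: TESOTf, 2,6-lutidine, CH2Cl2, −78 °C
Reagents that add atoms: triethylsilyl triflate (CC[Si](CC)(CC)OS(=O)(=O)C(F)(F)F)
Why: Silylation of the hindered C11 alcohol with the reactive triflate gives a TES ether that is easy to remove at the end.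

## West fragment (C1–C7)

Step 14
Reactants: 19 (S)-5-(hydroxymethyl)dihydrofuran-2(3H)-one
Product: 20 (S)-5-[(tert-butyldiphenylsilyloxy)methyl]dihydrofuran-2(3H)-one
Conditions: TBDPSCl, imidazole, CH2Cl2, rt
Reagents that add atoms: tert-butyldiphenylsilyl chloride (CC(C)(C)[Si](Cl)(c1ccccc1)c1ccccc1)
Why: Silyl protection of the primary alcohol of the chiral-pool lactone, whose stereocentre becomes C6 (S).

Step 15
Reactants: 20 (S)-5-[(tert-butyldiphenylsilyloxy)methyl]dihydrofuran-2(3H)-one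
Product: 21 (5S)-5-[(tert-butyldiphenylsilyloxy)methyl]tetrahydrofuran-2-ol (anomer mixture)
Conditions: i-Bu2AlH, CH2Cl2, −78 °C; aq KNaC4H4O6
Reagents that add atoms: none
Why: Low-temperature partial reduction of the lactone stops at the lactol because the tetrahedral aluminate is stable at −78 °C.

Step 16
Reactants: 21 (5S)-5-[(tert-butyldiphenylsilyloxy)methyl]tetrahydrofuran-2-ol
Product: 22 ethyl (2E,6S)-7-(tert-butyldiphenylsilyloxy)-6-hydroxy-2-methylhept-2-enoate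
Conditions: Ph3P=C(CH3)CO2Et, toluene, 80 °C
Reagents that add atoms: ethyl 2-(triphenylphosphoranylidene)propanoate (CCOC(=O)C(C)=P(c1ccccc1)(c1ccccc1)c1ccccc1)
Why: Wittig olefination of the open hydroxy-aldehyde form of the lactol with a stabilised α-methyl ylide gives the (E)-trisubstituted enoate (C2=C3) under thermodynamic control.

Step 17
Reactants: 22 ethyl (2E,6S)-7-(tert-butyldiphenylsilyloxy)-6-hydroxy-2-methylhept-2-enoate
Product: 23 ethyl (2E,6S)-7-(tert-butyldiphenylsilyloxy)-6-methoxy-2-methylhept-2-enoate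
Conditions: Me3OBF4, 1,8-bis(dimethylamino)naphthalene, CH2Cl2, rt
Reagents that add atoms: trimethyloxonium tetrafluoroborate (C[O+](C)C.F[B-](F)(F)F)
Why: Non-basic O-methylation of the C6 alcohol avoids oxa-Michael closure onto the enoate and silyl migration.

Step 18
Reactants: 23 ethyl (2E,6S)-7-(tert-butyldiphenylsilyloxy)-6-methoxy-2-methylhept-2-enoate
Product: 24 ethyl (2E,6S)-7-hydroxy-6-methoxy-2-methylhept-2-enoate
Conditions: TBAF, AcOH, THF, rt
Reagents that add atoms: none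
Why: Buffered fluoride desilylation frees the primary alcohol without alkoxide-mediated conjugate addition to the enoate.

Step 19
Reactants: 24 ethyl (2E,6S)-7-hydroxy-6-methoxy-2-methylhept-2-enoate
Product: 25 ethyl (2E,6S)-6-methoxy-2-methyl-7-oxohept-2-enoate
Conditions: Dess–Martin periodinane, NaHCO3, CH2Cl2, 0 °C to rt
Reagents that add atoms: none
Why: Neutral Dess–Martin oxidation gives the α-methoxy aldehyde without epimerising C6; it is used at once.

## Fragment union and endgame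

Step 20
Reactants: 18 (1R,2S,4S,5R,6S)-1-[3-bromo-5-(triisopropylsilyloxy)phenyl]-1-(tert-butyldimethylsilyloxy)-4-methoxy-2,6-dimethyl-5-(triethylsilyloxy)non-7-yne and 25 ethyl (2E,6S)-6-methoxy-2-methyl-7-oxohept-2-enoate
Product: 28 ethyl (2E,6S,7S,8E,10S,11R,12S,14S,15R)-15-[3-bromo-5-(triisopropylsilyloxy)phenyl]-15-(tert-butyldimethylsilyloxy)-7-hydroxy-6,12-dimethoxy-2,8,10,14-tetramethyl-11-(triethylsilyloxy)pentadeca-2,8-dienoate, via alkenylzirconocene 26 (not isolated), via alkenylzinc 27 (not isolated)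
Conditions: Cp2Zr(H)Cl, THF, 50 °C; ZnMe2, −78 °C; then 25, −78 to 0 °C; aq NH4Cl
Reagents that add atoms: none
Why: Syn hydrozirconation places Zr on the less hindered C8 and fixes the (8E) geometry, and after Wipf-type Zr-to-Zn transmetalation the alkenylzinc adds to the zinc chelate of the α-methoxy aldehyde (Cram chelate control) to give the 6,7-syn alcohol, C7 (S).

Step 21
Reactants: 28 ethyl (2E,6S,7S,8E,10S,11R,12S,14S,15R)-15-[3-bromo-5-(triisopropylsilyloxy)phenyl]-15-(tert-butyldimethylsilyloxy)-7-hydroxy-6,12-dimethoxy-2,8,10,14-tetramethyl-11-(triethylsilyloxy)pentadeca-2,8-dienoate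
Product: 29 ethyl (2E,6S,7S,8E,10S,11R,12S,14S,15R)-15-[3-bromo-5-(triisopropylsilyloxy)phenyl]-15-(tert-butyldimethylsilyloxy)-6,12-dimethoxy-2,8,10,14-tetramethyl-7,11-bis(triethylsilyloxy)pentadeca-2,8-dienoate
Conditions: TESOTf, 2,6-lutidine, CH2Cl2, −78 °C
Reagents that add atoms: triethylsilyl triflate (CC[Si](CC)(CC)OS(=O)(=O)C(F)(F)F)
Why: Silylation masks the allylic C7 alcohol during aminolysis and the hot copper-mediated cyclisation.

Step 22
Reactants: 29 ethyl (2E,6S,7S,8E,10S,11R,12S,14S,15R)-15-[3-bromo-5-(triisopropylsilyloxy)phenyl]-15-(tert-butyldimethylsilyloxy)-6,12-dimethoxy-2,8,10,14-tetramethyl-7,11-bis(triethylsilyloxy)pentadeca-2,8-dienoate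
Product: 30 (2E,6S,7S,8E,10S,11R,12S,14S,15R)-15-[3-bromo-5-(triisopropylsilyloxy)phenyl]-15-(tert-butyldimethylsilyloxy)-6,12-dimethoxy-2,8,10,14-tetramethyl-7,11-bis(triethylsilyloxy)pentadeca-2,8-dienamide
Conditions: AlMe3, NH4Cl, toluene, 0 to 50 °C; aq KNaC4H4O6
Reagents that add atoms: ammonium chloride ([NH4+].[Cl-])
Why: Weinreb aminolysis with the aluminium amide made from AlMe3 and NH4Cl turns the ester directly into the primary amide without aqueous base, so the aryl silyl ether survives.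

Step 23
Reactants: 30 (2E,6S,7S,8E,10S,11R,12S,14S,15R)-15-[3-bromo-5-(triisopropylsilyloxy)phenyl]-15-(tert-butyldimethylsilyloxy)-6,12-dimethoxy-2,8,10,14-tetramethyl-7,11-bis(triethylsilyloxy)pentadeca-2,8-dienamide
Product: 31 7,11-bis-O-triethylsilyl-15-O-tert-butyldimethylsilyl-18-O-triisopropylsilyl derivative of the target macrolactam
Conditions: CuI (1 equiv), N,N'-dimethylethylenediamine, K2CO3, toluene (2 mM), 100 °C
Reagents that add atoms: none
Why: Intramolecular Goldberg–Buchwald N-arylation of the primary enamide by the aryl bromide closes the 19-membered lactam under high dilution, a macrocyclisation with close precedent on the 15-deoxy analogue of this chain; no stereocentre is touched.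

Step 24
Reactants: 31 7,11-bis-O-triethylsilyl-15-O-tert-butyldimethylsilyl-18-O-triisopropylsilyl derivative of the target macrolactam
Product: 32 CNP0366451.1 (target)
Conditions: TBAF, AcOH, THF, 0 °C to rt
Reagents that add atoms: none
Why: Buffered fluoride removes the aryl TIPS ether, the benzylic TBS ether and both TES ethers in one global desilylation without harming the enamide or the allylic and benzylic carbinols.

## Compound list

1 | 3-bromo-5-hydroxybenzaldehyde | O=Cc1cc(O)cc(Br)c1 | starting material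
2 | 3-bromo-5-(triisopropylsilyloxy)benzaldehyde | O=Cc1cc(O[Si](C(C)C)(C(C)C)C(C)C)cc(Br)c1 | intermediate
3 | (1R,2S)-1-[3-bromo-5-(triisopropylsilyloxy)phenyl]-2-methylbut-3-enyl diisopinocampheylborinate (Ipc from (−)-α-pinene) | C=C[C@H](C)[C@@H](OB([C@H]1C[C@H]2C[C@@H]([C@@H]1C)C2(C)C)[C@H]1C[C@H]2C[C@@H]([C@@H]1C)C2(C)C)c1cc(O[Si](C(C)C)(C(C)C)C(C)C)cc(Br)c1 | intermediate
4 | (1R,2S)-1-[3-bromo-5-(triisopropylsilyloxy)phenyl]-2-methylbut-3-en-1-ol | C=C[C@H](C)[C@@H](O)c1cc(O[Si](C(C)C)(C(C)C)C(C)C)cc(Br)c1 | intermediate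
5 | (1R,2S)-1-[3-bromo-5-(triisopropylsilyloxy)phenyl]-1-(tert-butyldimethylsilyloxy)-2-methylbut-3-ene | C=C[C@H](C)[C@@H](O[Si](C)(C)C(C)(C)C)c1cc(O[Si](C(C)C)(C(C)C)C(C)C)cc(Br)c1 | intermediate
6 | 9-[(3S,4R)-4-[3-bromo-5-(triisopropylsilyloxy)phenyl]-4-(tert-butyldimethylsilyloxy)-3-methylbutyl]-9-borabicyclo[3.3.1]nonane | B1(CC[C@H](C)[C@@H](O[Si](C)(C)C(C)(C)C)c2cc(O[Si](C(C)C)(C(C)C)C(C)C)cc(Br)c2)C2CCCC1CCC2 | intermediate
7 | (3S,4R)-4-[3-bromo-5-(triisopropylsilyloxy)phenyl]-4-(tert-butyldimethylsilyloxy)-3-methylbutan-1-ol | OCC[C@H](C)[C@@H](O[Si](C)(C)C(C)(C)C)c1cc(O[Si](C(C)C)(C(C)C)C(C)C)cc(Br)c1 | intermediate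
8 | (3S,4R)-4-[3-bromo-5-(triisopropylsilyloxy)phenyl]-4-(tert-butyldimethylsilyloxy)-3-methylbutanal | O=CC[C@H](C)[C@@H](O[Si](C)(C)C(C)(C)C)c1cc(O[Si](C(C)C)(C(C)C)C(C)C)cc(Br)c1 | intermediate
9 | (1R,2S,4S,5E)-1-[3-bromo-5-(triisopropylsilyloxy)phenyl]-1-(tert-butyldimethylsilyloxy)-2-methyldec-5-en-4-ol | CCCC/C=C/[C@@H](O)C[C@H](C)[C@@H](O[Si](C)(C)C(C)(C)C)c1cc(O[Si](C(C)C)(C(C)C)C(C)C)cc(Br)c1 | intermediate
10 | (1R,2S,4S,5E)-1-[3-bromo-5-(triisopropylsilyloxy)phenyl]-1-(tert-butyldimethylsilyloxy)-4-methoxy-2-methyldec-5-ene | CCCC/C=C/[C@@H](OC)C[C@H](C)[C@@H](O[Si](C)(C)C(C)(C)C)c1cc(O[Si](C(C)C)(C(C)C)C(C)C)cc(Br)c1 | intermediate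
11 | 3-butyl-5-[(1S,3S,4R)-4-[3-bromo-5-(triisopropylsilyloxy)phenyl]-4-(tert-butyldimethylsilyloxy)-1-methoxy-3-methylbutyl]-1,2,4-trioxolane (ozonide, ring epimers) | CCCCC1OOC(O1)[C@@H](OC)C[C@H](C)[C@@H](O[Si](C)(C)C(C)(C)C)c1cc(O[Si](C(C)C)(C(C)C)C(C)C)cc(Br)c1 | intermediate
12 | (2S,4S,5R)-5-[3-bromo-5-(triisopropylsilyloxy)phenyl]-5-(tert-butyldimethylsilyloxy)-2-methoxy-4-methylpentanal | O=C[C@@H](OC)C[C@H](C)[C@@H](O[Si](C)(C)C(C)(C)C)c1cc(O[Si](C(C)C)(C(C)C)C(C)C)cc(Br)c1 | intermediate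
13 | pent-3-yn-2-one | CC#CC(C)=O | starting material
14 | (S)-pent-3-yn-2-ol | CC#C[C@H](C)O | intermediate
15 | (S)-pent-3-yn-2-yl methanesulfonate | CC#C[C@H](C)OS(C)(=O)=O | intermediate
16 | (M)-tributyl(penta-2,3-dien-2-yl)stannane | CC([H])=[C@]=C(C)[Sn](CCCC)(CCCC)CCCC | intermediate
17 | (1R,2S,4S,5R,6S)-1-[3-bromo-5-(triisopropylsilyloxy)phenyl]-1-(tert-butyldimethylsilyloxy)-4-methoxy-2,6-dimethylnon-7-yn-5-ol | CC#C[C@H](C)[C@@H](O)[C@@H](OC)C[C@H](C)[C@@H](O[Si](C)(C)C(C)(C)C)c1cc(O[Si](C(C)C)(C(C)C)C(C)C)cc(Br)c1 | intermediate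
18 | (1R,2S,4S,5R,6S)-1-[3-bromo-5-(triisopropylsilyloxy)phenyl]-1-(tert-butyldimethylsilyloxy)-4-methoxy-2,6-dimethyl-5-(triethylsilyloxy)non-7-yne (East fragment) | CC#C[C@H](C)[C@@H](O[Si](CC)(CC)CC)[C@@H](OC)C[C@H](C)[C@@H](O[Si](C)(C)C(C)(C)C)c1cc(O[Si](C(C)C)(C(C)C)C(C)C)cc(Br)c1 | intermediate
19 | (S)-5-(hydroxymethyl)dihydrofuran-2(3H)-one | OC[C@@H]1CCC(=O)O1 | starting material
20 | (S)-5-[(tert-butyldiphenylsilyloxy)methyl]dihydrofuran-2(3H)-one | CC(C)(C)[Si](c1ccccc1)(c1ccccc1)OC[C@@H]1CCC(=O)O1 | intermediate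
21 | (5S)-5-[(tert-butyldiphenylsilyloxy)methyl]tetrahydrofuran-2-ol (anomer mixture) | CC(C)(C)[Si](c1ccccc1)(c1ccccc1)OC[C@@H]1CCC(O)O1 | intermediate
22 | ethyl (2E,6S)-7-(tert-butyldiphenylsilyloxy)-6-hydroxy-2-methylhept-2-enoate | CCOC(=O)/C(C)=C/CC[C@H](O)CO[Si](c1ccccc1)(c1ccccc1)C(C)(C)C | intermediate
23 | ethyl (2E,6S)-7-(tert-butyldiphenylsilyloxy)-6-methoxy-2-methylhept-2-enoate | CCOC(=O)/C(C)=C/CC[C@H](OC)CO[Si](c1ccccc1)(c1ccccc1)C(C)(C)C | intermediate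
24 | ethyl (2E,6S)-7-hydroxy-6-methoxy-2-methylhept-2-enoate | CCOC(=O)/C(C)=C/CC[C@H](OC)CO | intermediate
25 | ethyl (2E,6S)-6-methoxy-2-methyl-7-oxohept-2-enoate (West fragment) | CCOC(=O)/C(C)=C/CC[C@H](OC)C=O | intermediate
26 | (E)-alkenyl(chloro)zirconocene from 18 (Zr on C8, trans to C10) | Cl[Zr](C1C=CC=C1)(C1C=CC=C1)/C(C)=C/[C@H](C)[C@@H](O[Si](CC)(CC)CC)[C@@H](OC)C[C@H](C)[C@@H](O[Si](C)(C)C(C)(C)C)c1cc(O[Si](C(C)C)(C(C)C)C(C)C)cc(Br)c1 | intermediate
27 | (E)-alkenyl(methyl)zinc from 26 (Zn on C8) | C[Zn]/C(C)=C/[C@H](C)[C@@H](O[Si](CC)(CC)CC)[C@@H](OC)C[C@H](C)[C@@H](O[Si](C)(C)C(C)(C)C)c1cc(O[Si](C(C)C)(C(C)C)C(C)C)cc(Br)c1 | intermediate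
28 | ethyl (2E,6S,7S,8E,10S,11R,12S,14S,15R)-15-[3-bromo-5-(triisopropylsilyloxy)phenyl]-15-(tert-butyldimethylsilyloxy)-7-hydroxy-6,12-dimethoxy-2,8,10,14-tetramethyl-11-(triethylsilyloxy)pentadeca-2,8-dienoate | CCOC(=O)/C(C)=C/CC[C@H](OC)[C@@H](O)/C(C)=C/[C@H](C)[C@@H](O[Si](CC)(CC)CC)[C@@H](OC)C[C@H](C)[C@@H](O[Si](C)(C)C(C)(C)C)c1cc(O[Si](C(C)C)(C(C)C)C(C)C)cc(Br)c1 | intermediate
29 | ethyl (2E,6S,7S,8E,10S,11R,12S,14S,15R)-15-[3-bromo-5-(triisopropylsilyloxy)phenyl]-15-(tert-butyldimethylsilyloxy)-6,12-dimethoxy-2,8,10,14-tetramethyl-7,11-bis(triethylsilyloxy)pentadeca-2,8-dienoate | CCOC(=O)/C(C)=C/CC[C@H](OC)[C@@H](O[Si](CC)(CC)CC)/C(C)=C/[C@H](C)[C@@H](O[Si](CC)(CC)CC)[C@@H](OC)C[C@H](C)[C@@H](O[Si](C)(C)C(C)(C)C)c1cc(O[Si](C(C)C)(C(C)C)C(C)C)cc(Br)c1 | intermediate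
30 | (2E,6S,7S,8E,10S,11R,12S,14S,15R)-15-[3-bromo-5-(triisopropylsilyloxy)phenyl]-15-(tert-butyldimethylsilyloxy)-6,12-dimethoxy-2,8,10,14-tetramethyl-7,11-bis(triethylsilyloxy)pentadeca-2,8-dienamide | NC(=O)/C(C)=C/CC[C@H](OC)[C@@H](O[Si](CC)(CC)CC)/C(C)=C/[C@H](C)[C@@H](O[Si](CC)(CC)CC)[C@@H](OC)C[C@H](C)[C@@H](O[Si](C)(C)C(C)(C)C)c1cc(O[Si](C(C)C)(C(C)C)C(C)C)cc(Br)c1 | intermediate
31 | tetrasilylated macrolactam: target carrying 7-O-TES, 11-O-TES, 15-O-TBS and phenol O-TIPS (19-membered lactam, N on C20) | CO[C@H]1C[C@H](C)[C@@H](O[Si](C)(C)C(C)(C)C)c2cc(O[Si](C(C)C)(C(C)C)C(C)C)cc(c2)NC(=O)/C(C)=C/CC[C@H](OC)[C@@H](O[Si](CC)(CC)CC)/C(C)=C/[C@H](C)[C@H]1O[Si](CC)(CC)CC | intermediate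
32 | CNP0366451.1: 19-membered lactam with (2E,6S,7S,8E,10S,11R,12S,14S,15R)-7,11,15-trihydroxy-6,12-dimethoxy-2,8,10,14-tetramethyl chain C1–C15 spanning C16 and N–C20 of a 5-hydroxy-1,3-phenylene | CO[C@H]1C[C@H](C)[C@@H](O)c2cc(O)cc(c2)NC(=O)/C(C)=C/CC[C@H](OC)[C@@H](O)/C(C)=C/[C@H](C)[C@H]1O | target

## Totals and risk

Total step count: 24.
Longest linear sequence: 15 steps (steps 1–8, 12, 13, 20–24, from 1 to 32).

Three steps most likely to fail:

**Step 6 (asymmetric alkenylzinc addition to an α-unbranched aldehyde; ee may be eroded and self-aldol can compete).** The fallback sets out from 8 and returns at 9. The same (E)-hex-1-enyl(methyl)zinc is added without the chiral ligand, giving the C12-epimeric alcohol mixture (1R,2S,4RS,5E)-1-[3-bromo-5-(triisopropylsilyloxy)phenyl]-1-(tert-butyldimethylsilyloxy)-2-methyldec-5-en-4-ol F1. Dess–Martin oxidation converts it into the enone (1R,2S,5E)-1-[3-bromo-5-(triisopropylsilyloxy)phenyl]-1-(tert-butyldimethylsilyloxy)-2-methyldec-5-en-4-one F2. Reduction with (R)-2-methyl-CBS-oxazaborolidine and catecholborane in toluene at −78 °C, with the alkenyl group as the large substituent, then sets C12 (S) by reagent control and gives 9.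

**Step 20 (regioselective hydrozirconation of the internal alkyne and chelation-controlled addition; either selectivity may be modest, and residual Zr–H can reduce 25).** The fallback sets out from 18 and returns at 28. Hydrozirconation of 18 with Cp2Zr(H)Cl followed by iodine gives the vinyl iodide (1R,2S,4S,5R,6S,7E)-1-[3-bromo-5-(triisopropylsilyloxy)phenyl]-1-(tert-butyldimethylsilyloxy)-8-iodo-4-methoxy-2,6-dimethyl-5-(triethylsilyloxy)non-7-ene F3, which can be purified from its regioisomer. CrCl2 with catalytic NiCl2 in DMSO couples F3 with 25 (the aryl bromide and ester are inert) to give the C7-epimeric alcohols, the (7RS) form of 28, F4. Dess–Martin oxidation gives the 7-oxo compound ethyl (2E,6S,8E,10S,11R,12S,14S,15R)-15-[3-bromo-5-(triisopropylsilyloxy)phenyl]-15-(tert-butyldimethylsilyloxy)-6,12-dimethoxy-2,8,10,14-tetramethyl-7-oxo-11-(triethylsilyloxy)pentadeca-2,8-dienoate F5. Reduction with (S)-2-methyl-CBS-oxazaborolidine and catecholborane delivers the (7S)-alcohol 28.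

**Step 23 (copper-mediated macrocyclisation; also exposed to a sluggish aminolysis in step 22).** The fallback sets out from 29, bypasses 30, and returns at 31 by a classical macrolactamisation. Pd2(dba)3/BINAP/Cs2CO3 amination of 29 with benzophenone imine in toluene at 90 °C gives the N-(diphenylmethylene)aniline analogue of 29, F6. NH2OH·HCl/NaOAc in MeOH frees the aniline, the 3-amino-aryl analogue of 29, F7. Me3SnOH in 1,2-dichloroethane at 80 °C cleaves the ethyl ester to the amino acid, the seco acid, F8. BOP-Cl and i-Pr2NEt in toluene under high dilution at 85 °C then close the anilide to give 31.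

## Further compounds

F1 | step 6 | (1R,2S,4RS,5E)-1-[3-bromo-5-(triisopropylsilyloxy)phenyl]-1-(tert-butyldimethylsilyloxy)-2-methyldec-5-en-4-ol | CCCC/C=C/C(O)C[C@H](C)[C@@H](O[Si](C)(C)C(C)(C)C)c1cc(O[Si](C(C)C)(C(C)C)C(C)C)cc(Br)c1
F2 | step 6 | (1R,2S,5E)-1-[3-bromo-5-(triisopropylsilyloxy)phenyl]-1-(tert-butyldimethylsilyloxy)-2-methyldec-5-en-4-one | CCCC/C=C/C(=O)C[C@H](C)[C@@H](O[Si](C)(C)C(C)(C)C)c1cc(O[Si](C(C)C)(C(C)C)C(C)C)cc(Br)c1
F3 | step 20 | (1R,2S,4S,5R,6S,7E)-1-[3-bromo-5-(triisopropylsilyloxy)phenyl]-1-(tert-butyldimethylsilyloxy)-8-iodo-4-methoxy-2,6-dimethyl-5-(triethylsilyloxy)non-7-ene | I/C(C)=C/[C@H](C)[C@@H](O[Si](CC)(CC)CC)[C@@H](OC)C[C@H](C)[C@@H](O[Si](C)(C)C(C)(C)C)c1cc(O[Si](C(C)C)(C(C)C)C(C)C)cc(Br)c1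
F4 | step 20 | (7RS) form of 28 (C7-epimer mixture) | CCOC(=O)/C(C)=C/CC[C@H](OC)C(O)/C(C)=C/[C@H](C)[C@@H](O[Si](CC)(CC)CC)[C@@H](OC)C[C@H](C)[C@@H](O[Si](C)(C)C(C)(C)C)c1cc(O[Si](C(C)C)(C(C)C)C(C)C)cc(Br)c1
F5 | step 20 | ethyl (2E,6S,8E,10S,11R,12S,14S,15R)-15-[3-bromo-5-(triisopropylsilyloxy)phenyl]-15-(tert-butyldimethylsilyloxy)-6,12-dimethoxy-2,8,10,14-tetramethyl-7-oxo-11-(triethylsilyloxy)pentadeca-2,8-dienoate | CCOC(=O)/C(C)=C/CC[C@H](OC)C(=O)/C(C)=C/[C@H](C)[C@@H](O[Si](CC)(CC)CC)[C@@H](OC)C[C@H](C)[C@@H](O[Si](C)(C)C(C)(C)C)c1cc(O[Si](C(C)C)(C(C)C)C(C)C)cc(Br)c1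
F6 | step 23 | N-(diphenylmethylene)aniline analogue of 29 (N=CPh2 in place of Br) | CCOC(=O)/C(C)=C/CC[C@H](OC)[C@@H](O[Si](CC)(CC)CC)/C(C)=C/[C@H](C)[C@@H](O[Si](CC)(CC)CC)[C@@H](OC)C[C@H](C)[C@@H](O[Si](C)(C)C(C)(C)C)c1cc(O[Si](C(C)C)(C(C)C)C(C)C)cc(N=C(c2ccccc2)c2ccccc2)c1
F7 | step 23 | aniline ester (NH2 in place of Br in 29) | CCOC(=O)/C(C)=C/CC[C@H](OC)[C@@H](O[Si](CC)(CC)CC)/C(C)=C/[C@H](C)[C@@H](O[Si](CC)(CC)CC)[C@@H](OC)C[C@H](C)[C@@H](O[Si](C)(C)C(C)(C)C)c1cc(O[Si](C(C)C)(C(C)C)C(C)C)cc(N)c1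
F8 | step 23 | amino acid (seco acid of 31) | OC(=O)/C(C)=C/CC[C@H](OC)[C@@H](O[Si](CC)(CC)CC)/C(C)=C/[C@H](C)[C@@H](O[Si](CC)(CC)CC)[C@@H](OC)C[C@H](C)[C@@H](O[Si](C)(C)C(C)(C)C)c1cc(O[Si](C(C)C)(C(C)C)C(C)C)cc(N)c1
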